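The route rests on disconnecting C13–C14 of the dihydrofuran ring (C13–C14=C15–O–C16). A rhodium carbene from a diazoacetate on the C16 oxygen inserts into C13–H, in one operation making the quaternary bis-spiro carbon C13 and a spiro γ-lactone that is later reduced to the enol ether. The step exploits the tertiary C13–H bond of the furanone ring (O–C9–C11–C12–C13): it is α to the ring oxygen, 1,5 to the carbene, and is replaced with retention, so C14 takes the C10-facing position that hydrogen held and C16 stays on the C8 side. The precursor is the 9α,13-epoxy spiro tetrahydrofuran with C12, C6 and C19 silylated.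

Key step: step 20

Remarks on the chemistry (assumptions and design points)
- Atom numbers are labdane numbers (C1–C10 decalin, C11–C16 side chain, C17 on C8, C18/C19 on C4, C20 on C10); β is the face of C20.
- Step 2: the (R)-oxazaborolidinium catalyst is assumed to give the enantiomer drawn for 4; if the sense were opposite, the (S)-catalyst would be used unchanged.
- (2E)-Penta-2,4-dien-1-ol and (S)-solketal are taken as commercial.
- O16 stays benzylated until the furanone ring is closed: a free C16–OH would close the six-membered pyranone (6-endo) or, under gold, a furan.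
- C13 is brought in from (S)-solketal and never equilibrated: its two faces are flanked by C1H2 and C17H3 in near mirror-image positions, so no thermodynamic bias can be relied on.
- C12 is reduced so that O12 is cis to C16: H12 is then anti to the carbene arm, and O12 cannot reach C15 of the later enol ether.
- The 6β-OH, syn-axial to C19 and C20, is protected as TES; its hindrance should let it outlast the C12–OTES.

Step 1
Reactants: 1 (2E)-penta-2,4-dien-1-ol
Product: 2 tert-butyl(dimethyl)[(2E)-penta-2,4-dienyloxy]silane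
Conditions: TBSCl, imidazole, CH2Cl2, 0 °C to rt
Reagents that add atoms: tert-butyldimethylsilyl chloride, CC(C)(C)[Si](C)(C)Cl
Why: Imidazole-promoted silylation of a primary allylic alcohol; no stereocentre is involved.

Step 2
Reactants: 3 2,6-dimethyl-1,4-benzoquinone; 2 tert-butyl(dimethyl)[(2E)-penta-2,4-dienyloxy]silane
Product: 5 trans-fused enedione silyl ether, via cis-fused adduct 4 (not isolated)
Conditions: (R)-o-tolyl-CBS oxazaborolidine (20 mol %), Tf2NH (20 mol %), CH2Cl2, −78 to −20 °C; then DBU (0.5 equiv), 0 °C to rt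
Reagents that add atoms: none
Why: Enantioselective quinone Diels–Alder reaction under cationic oxazaborolidine catalysis, then base epimerisation: the catalyst binds the carbonyl flanked by C–H, the free diene terminus bonds to the methyl-bearing β-carbon and the substituted terminus to the CH carbon (endo), the shielded quinone face fixes C10, and DBU inverts C5 through the enedione enolate to the trans ring fusion expected to be favoured for such flattened enediones.

Step 3
Reactants: 5 trans-fused enedione silyl ether
Product: 8 trans-fused enedione acid, via primary alcohol 6 (not isolated), via aldehyde 7 (not isolated)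
Conditions: CrO3, H2SO4, H2O, acetone, 0 °C to rt
Reagents that add atoms: water, O
Why: Jones oxidation, in which the acidic medium removes the primary silyl ether and chromic acid takes the alcohol through the aldehyde hydrate to the acid; C4 is epimerisable and is settled in step 6.

Step 4
Reactants: 8 trans-fused enedione acid
Product: 9 trans-fused enedione methyl ester
Conditions: MeI, KHCO3, DMF, rt
Reagents that add atoms: iodomethane, CI
Why: Carboxylate O-alkylation (SN2) with a base too weak to enolise the enedione; no stereocentre is touched.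

Step 5
Reactants: 9 trans-fused enedione methyl ester
Product: 10 saturated diketo ester (8β-methyl)
Conditions: H2 (1 atm), 10% Pd/C, EtOAc, rt
Reagents that add atoms: none
Why: Heterogeneous hydrogenation of C2=C3 and of the enedione C7=C8; hydrogen should add on the α face away from axial C20 (8β-methyl, provisional, corrected in step 6), and the neutral medium leaves C5 alone.

Step 6
Reactants: 10 saturated diketo ester (8β-methyl)
Product: 12 keto lactone (4α-H), via hydroxy keto ester 11 (not isolated)
Conditions: NaBH4 (1 equiv), MeOH–CH2Cl2, −40 °C; then NaOMe (0.3 equiv), MeOH, 50 °C; AcOH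
Reagents that add atoms: none
Why: Chemoselective borohydride reduction, then base-mediated epimerisation and lactonisation: hydride reaches only the C6 carbonyl (C9 is flanked by quaternary C10 and C8) and only from the α face, the β face being screened by axial C20, which sets 6β-OH; methoxide then equilibrates C8 to the equatorial 8α-methyl and C4 through the ester enolate, the 4β epimer being drained as the 19,6β-γ-lactone.

Step 7
Reactants: 12 keto lactone (4α-H)
Product: 13 keto lactone (4α-methyl)
Conditions: LDA (2.3 equiv), THF, −78 to −40 °C; MeI (1.1 equiv), −78 °C; then MeOH, rt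
Reagents that add atoms: iodomethane, CI
Why: Dianion alkylation: the C8/C9 ketone enolate forms first, the more reactive lactone enolate is then methylated at C4 on the α face (the only open face of the cis-fused lactone, the β face being blocked by C20), which sets the C4 quaternary centre, and the equilibrating methanol quench returns the 8α-methyl ketone.

Step 8
Reactants: 14 (S)-solketal
Product: 15 (R)-2,2-dimethyl-1,3-dioxolane-4-carbaldehyde
Conditions: (COCl)2, DMSO, CH2Cl2, −78 °C; Et3N, −78 to 0 °C
Reagents that add atoms: none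
Why: Swern oxidation; the α-alkoxy stereocentre survives at low temperature.

Step 9
Reactants: 15 (R)-2,2-dimethyl-1,3-dioxolane-4-carbaldehyde
Product: 16 (S)-4-ethynyl-2,2-dimethyl-1,3-dioxolane
Conditions: dimethyl (1-diazo-2-oxopropyl)phosphonate, K2CO3, MeOH, 0 °C to rt
Reagents that add atoms: dimethyl (1-diazo-2-oxopropyl)phosphonate, CC(=O)C(=[N+]=[N-])P(=O)(OC)OC
Why: Seyferth–Gilbert homologation with the Ohira–Bestmann reagent, a one-carbon extension to the terminal alkyne that leaves the stereocentre untouched.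

Step 10
Reactants: 16 (S)-4-ethynyl-2,2-dimethyl-1,3-dioxolane
Product: 17 (S)-but-3-yne-1,2-diol
Conditions: Dowex 50W (H+), MeOH–H2O, rt
Reagents that add atoms: none
Why: Acid-catalysed acetal hydrolysis; no bond to the stereocentre is broken.

Step 11
Reactants: 17 (S)-but-3-yne-1,2-diol
Product: 18 (S)-1-(benzyloxy)but-3-yn-2-ol
Conditions: BnBr, Bu2SnCl2 (10 mol %), K2CO3, Bu4NBr (10 mol %), MeCN, 60 °C
Reagents that add atoms: benzyl bromide, BrCc1ccccc1
Why: Tin-catalysed regioselective O-alkylation through a stannylene acetal, which activates the primary oxygen of a 1,2-diol.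

Step 12
Reactants: 13 keto lactone (4α-methyl); 18 (S)-1-(benzyloxy)but-3-yn-2-ol
Product: 19 propargylic diol
Conditions: 18, n-BuLi (2 equiv per 18), THF, −78 °C; CeCl3, −78 °C; then 13, −78 to −30 °C; aq. NH4Cl
Reagents that add atoms: none
Why: 1,2-Addition of a cerium acetylide, a weakly basic nucleophile that should add to the hindered, enolisable C9 ketone faster than to the neopentyl lactone carbonyl; attack is expected along the axial α direction anti to C20 (9α-alkynyl), a centre that step 13 erases, while C13 keeps its solketal-derived configuration.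

Step 13
Reactants: 19 propargylic diol
Product: 21 spiro furanone lactone, via hydroxy enone 20 (not isolated)
Conditions: Ph3PAuNTf2 (5 mol %), MeOH (2 equiv), toluene, rt; then TsOH·H2O (20 mol %), CH2Cl2, rt
Reagents that add atoms: none
Why: Gold(I)-catalysed Meyer–Schuster rearrangement (the tertiary C9 carbinol migrates, not the electron-poor secondary C13 carbinol), then acid-catalysed intramolecular oxa-Michael addition (5-endo closure through the protonated enone): the C13 hydroxyl adds to C9 on the α face, axial and anti to C20 and also the thermodynamic outcome of this reversible addition, which sets C9; the benzyl group on O16 leaves the five-membered ring as the only closure, and the mild acid should not enolise C13.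

Step 14
Reactants: 21 spiro furanone lactone
Product: 22 6β,12,19-triol 16-benzyl ether
Conditions: LiAlH4, THF, −78 to 0 °C; Rochelle salt
Reagents that add atoms: none
Why: Aluminium hydride reduction: the C12 ketone is attacked from the face opposite the CH2OBn group on C13, which sets C12 with O12 cis to C16 (either epimer would serve, as C12 is re-oxidised), and the lactone is opened to the 6β,19-diol.

Step 15
Reactants: 22 6β,12,19-triol 16-benzyl ether
Product: 23 19-O-TBS diol
Conditions: TBSCl (1.1 equiv), imidazole, DMF, 0 °C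
Reagents that add atoms: tert-butyldimethylsilyl chloride, CC(C)(C)[Si](C)(C)Cl
Why: Silylation selective for the only primary hydroxyl (C19) over the secondary C12–OH and the very hindered 6β-OH.

Step 16
Reactants: 23 19-O-TBS diol
Product: 24 6,12-bis-O-TES 19-O-TBS 16-benzyl ether
Conditions: TESOTf (3 equiv), 2,6-lutidine, CH2Cl2, −78 to 0 °C
Reagents that add atoms: triethylsilyl triflate, CC[Si](CC)(CC)OS(=O)(=O)C(F)(F)F
Why: Silyl triflate silylation, reactive enough for the syn-axially hindered 6β-OH and the C12–OH.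

Step 17
Reactants: 24 6,12-bis-O-TES 19-O-TBS 16-benzyl ether
Product: 25 C16 alcohol
Conditions: H2 (1 atm), 10% Pd/C, EtOAc, rt
Reagents that add atoms: none
Why: Hydrogenolysis of the benzyl ether in a neutral, aprotic medium that leaves the silyl ethers; the molecule holds no other reducible group.

Step 18
Reactants: 25 C16 alcohol
Product: 26 C16 bromoacetate
Conditions: BrCH2COBr, pyridine, CH2Cl2, −20 to 0 °C
Reagents that add atoms: bromoacetyl bromide, BrCC(=O)Br
Why: Acylation of the only free (primary) hydroxyl with an acyl bromide.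

Step 19
Reactants: 26 C16 bromoacetate
Product: 28 C16 diazoacetate, via N-alkyl ditosylhydrazide 27 (not isolated)
Conditions: TsNHNHTs, DBU, THF, 0 °C
Reagents that add atoms: N,N′-ditosylhydrazine, Cc1ccc(cc1)S(=O)(=O)NNS(=O)(=O)c1ccc(C)cc1
Why: Diazoacetate synthesis from a bromoacetate: N-alkylation of the ditosylhydrazide anion, then base-induced loss of two sulfinates; no stereocentre is touched.

Step 20
Reactants: 28 C16 diazoacetate
Product: 29 spiro γ-lactone
Conditions: Rh2(cap)4 (1 mol %), CH2Cl2, reflux, 28 added by syringe pump over 8 h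
Reagents that add atoms: none
Why: The rhodium(II) carbene formed from 28 by loss of N2 inserts into the C13–H bond through a concerted, asynchronous three-centre transition state in which the positive charge building on C13 is stabilised by the lone pair of the furanone-ring oxygen. The closest known reaction type is the dirhodium carboxamidate-catalysed conversion of alkyl diazoacetates into γ-lactones by insertion next to an ether oxygen. The lactone ring C13–C14–C15–O–C16 closes by 1,5-insertion, the carbene carbon C14 bonding to the γ-carbon C13. C13 is the only new stereocentre and is set by retention: C14 enters on the face the hydrogen held (C10 side), so its configuration is the one brought in from (S)-solketal. The step needs site selectivity for C13–H and chemoselectivity against carbene dimerisation and oxonium-ylide formation: C13–H is the only C–H that gives a five-membered ring, C12–H lies anti to the C16 arm so a δ-lactone would have to be trans-fused, C16–H would give a strained β-lactone, and the electron-rich carboxamidate ligands with slow addition favour C–H insertion. C12 is carried as a silyl ether because a C12 carbonyl would deactivate C13–H.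

Step 21
Reactants: 29 spiro γ-lactone
Product: 30 lactol
Conditions: DIBAL-H (1.2 equiv), CH2Cl2, −78 °C; Rochelle salt
Reagents that add atoms: none
Why: Partial reduction of a γ-lactone to the lactol at low temperature; the anomeric centre is inconsequential.

Step 22
Reactants: 30 lactol
Product: 32 enol ether (12-OTES), via lactol mesylate 31 (not isolated)
Conditions: MsCl, Et3N, CH2Cl2, 0 °C; then reflux
Reagents that add atoms: none
Why: Lactol dehydration by mesylation and base-induced elimination through the oxocarbenium ion, giving the C14=C15 enol ether; C13 is quaternary and cannot be affected.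

Step 23
Reactants: 32 enol ether (12-OTES)
Product: 33 C12 alcohol
Conditions: HF·pyridine, pyridine, THF, 0 °C
Reagents that add atoms: none
Why: Buffered fluoride desilylation, expected to be selective for the C12 triethylsilyl ether over the primary TBS ether and the far more hindered 6β-OTES, and mild enough for the enol ether.

Step 24
Reactants: 33 C12 alcohol
Product: 34 C12 ketone (6-OTES, 19-OTBS)
Conditions: Dess–Martin periodinane, NaHCO3, CH2Cl2, 0 °C to rt
Reagents that add atoms: none
Why: Buffered Dess–Martin oxidation of the secondary alcohol; it removes the C12 stereocentre and tolerates the enol ether.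

Step 25
Reactants: 34 C12 ketone (6-OTES, 19-OTBS)
Product: 35 CNP0176827.1
Conditions: HF·pyridine (excess), pyridine, THF, 0 °C to rt
Reagents that add atoms: none
Why: Global fluoride desilylation under buffered conditions that spare the enol ether and the β-alkoxy ketone; no stereocentre is touched.

Compound list
1 | (2E)-penta-2,4-dien-1-ol | OC/C=C/C=C | starting material
2 | tert-butyl(dimethyl)[(2E)-penta-2,4-dienyloxy]silane | CC(C)(C)[Si](C)(C)OC/C=C/C=C | intermediate
3 | 2,6-dimethyl-1,4-benzoquinone | CC1=CC(=O)C=C(C)C1=O | starting material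
4 | cis-fused adduct: 4α-(TBSO-methyl)-8,10β-dimethyl-5β-H-decalin-2,7-diene-6,9-dione | CC1=CC(=O)[C@@H]2[C@H](CO[Si](C)(C)C(C)(C)C)C=CC[C@]2(C)C1=O | intermediate
5 | trans-fused enedione silyl ether (5α-H epimer of 4) | CC1=CC(=O)[C@H]2[C@H](CO[Si](C)(C)C(C)(C)C)C=CC[C@]2(C)C1=O | intermediate
6 | trans-fused enedione primary alcohol (4α-CH2OH) | CC1=CC(=O)[C@H]2[C@H](CO)C=CC[C@]2(C)C1=O | intermediate
7 | trans-fused enedione aldehyde (4α-CHO) | CC1=CC(=O)[C@H]2[C@H](C=O)C=CC[C@]2(C)C1=O | intermediate
8 | trans-fused enedione acid (4α-CO2H) | CC1=CC(=O)[C@H]2[C@H](C(=O)O)C=CC[C@]2(C)C1=O | intermediate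
9 | trans-fused enedione methyl ester | CC1=CC(=O)[C@H]2[C@H](C(=O)OC)C=CC[C@]2(C)C1=O | intermediate
10 | methyl 8β,10β-dimethyl-6,9-dioxo-5α-decalin-4α-carboxylate | C[C@H]1CC(=O)[C@H]2[C@H](C(=O)OC)CCC[C@]2(C)C1=O | intermediate
11 | methyl 6β-hydroxy-8β,10β-dimethyl-9-oxo-5α-decalin-4α-carboxylate | C[C@H]1C[C@@H](O)[C@H]2[C@H](C(=O)OC)CCC[C@]2(C)C1=O | intermediate
12 | keto lactone: 8α,10β-dimethyl-9-oxo-5α-decalin-19,6β-olide (4α-H) | C[C@@H]1C[C@H]2OC(=O)[C@H]3CCC[C@](C)(C1=O)[C@@H]23 | intermediate
13 | keto lactone: 4α,8α,10β-trimethyl-9-oxo-5α-decalin-19,6β-olide | C[C@@H]1C[C@H]2OC(=O)[C@@]3(C)CCC[C@](C)(C1=O)[C@@H]23 | intermediate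
14 | (S)-solketal, (S)-(2,2-dimethyl-1,3-dioxolan-4-yl)methanol | OC[C@H]1COC(C)(C)O1 | starting material
15 | (R)-2,2-dimethyl-1,3-dioxolane-4-carbaldehyde | O=C[C@H]1COC(C)(C)O1 | intermediate
16 | (S)-4-ethynyl-2,2-dimethyl-1,3-dioxolane | C#C[C@H]1COC(C)(C)O1 | intermediate
17 | (S)-but-3-yne-1,2-diol | C#C[C@H](O)CO | intermediate
18 | (S)-1-(benzyloxy)but-3-yn-2-ol | C#C[C@H](O)COCc1ccccc1 | intermediate
19 | propargylic diol: 9β-hydroxy-9α-[(3S)-4-benzyloxy-3-hydroxybut-1-ynyl] derivative of 13 | C[C@@H]1C[C@H]2OC(=O)[C@@]3(C)CCC[C@](C)([C@]1(O)C#C[C@H](O)COCc1ccccc1)[C@@H]23 | intermediate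
20 | α′-hydroxy enone (C9=C11, C12 ketone, 13-OH, 16-OBn; E isomer drawn, geometry inconsequential) | C[C@@H]1C[C@H]2OC(=O)[C@@]3(C)CCC[C@](C)(/C1=C/C(=O)[C@H](O)COCc1ccccc1)[C@@H]23 | intermediate
21 | spiro furanone lactone: 9α,13-epoxy-12-oxo-19,6β-olide, 16-OBn, H13 on the C10 side | C[C@@H]1C[C@H]2OC(=O)[C@@]3(C)CCC[C@](C)([C@@]14CC(=O)[C@@H](COCc5ccccc5)O4)[C@@H]23 | intermediate
22 | 9α,13-epoxy-6β,12,19-triol 16-benzyl ether (O12 cis to C16) | C[C@@H]1C[C@@H](O)[C@H]2[C@@](C)(CO)CCC[C@]2(C)[C@@]12C[C@@H](O)[C@@H](COCc3ccccc3)O2 | intermediate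
23 | 19-O-TBS 6β,12-diol 16-benzyl ether | C[C@@H]1C[C@@H](O)[C@H]2[C@@](C)(CO[Si](C)(C)C(C)(C)C)CCC[C@]2(C)[C@@]12C[C@@H](O)[C@@H](COCc3ccccc3)O2 | intermediate
24 | 6,12-bis-O-TES 19-O-TBS 16-benzyl ether | C[C@@H]1C[C@@H](O[Si](CC)(CC)CC)[C@H]2[C@@](C)(CO[Si](C)(C)C(C)(C)C)CCC[C@]2(C)[C@@]12C[C@@H](O[Si](CC)(CC)CC)[C@@H](COCc3ccccc3)O2 | intermediate
25 | C16 alcohol (6,12-bis-O-TES, 19-O-TBS) | C[C@@H]1C[C@@H](O[Si](CC)(CC)CC)[C@H]2[C@@](C)(CO[Si](C)(C)C(C)(C)C)CCC[C@]2(C)[C@@]12C[C@@H](O[Si](CC)(CC)CC)[C@@H](CO)O2 | intermediate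
26 | C16 bromoacetate | C[C@@H]1C[C@@H](O[Si](CC)(CC)CC)[C@H]2[C@@](C)(CO[Si](C)(C)C(C)(C)C)CCC[C@]2(C)[C@@]12C[C@@H](O[Si](CC)(CC)CC)[C@@H](COC(=O)CBr)O2 | intermediate
27 | C16 (N,N′-ditosylhydrazino)acetate | C[C@@H]1C[C@@H](O[Si](CC)(CC)CC)[C@H]2[C@@](C)(CO[Si](C)(C)C(C)(C)C)CCC[C@]2(C)[C@@]12C[C@@H](O[Si](CC)(CC)CC)[C@@H](COC(=O)CN(NS(=O)(=O)c3ccc(C)cc3)S(=O)(=O)c3ccc(C)cc3)O2 | intermediate
28 | C16 diazoacetate (C13–H insertion precursor) | C[C@@H]1C[C@@H](O[Si](CC)(CC)CC)[C@H]2[C@@](C)(CO[Si](C)(C)C(C)(C)C)CCC[C@]2(C)[C@@]12C[C@@H](O[Si](CC)(CC)CC)[C@@H](COC(=O)C=[N+]=[N-])O2 | intermediate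
29 | spiro γ-lactone (C13–C14 formed; 12-OTES) | C[C@@H]1C[C@@H](O[Si](CC)(CC)CC)[C@H]2[C@@](C)(CO[Si](C)(C)C(C)(C)C)CCC[C@]2(C)[C@@]12C[C@@H](O[Si](CC)(CC)CC)[C@]1(CC(=O)OC1)O2 | intermediate
30 | lactol (C15 anomers) | C[C@@H]1C[C@@H](O[Si](CC)(CC)CC)[C@H]2[C@@](C)(CO[Si](C)(C)C(C)(C)C)CCC[C@]2(C)[C@@]12C[C@@H](O[Si](CC)(CC)CC)[C@]1(CC(O)OC1)O2 | intermediate
31 | lactol mesylate | C[C@@H]1C[C@@H](O[Si](CC)(CC)CC)[C@H]2[C@@](C)(CO[Si](C)(C)C(C)(C)C)CCC[C@]2(C)[C@@]12C[C@@H](O[Si](CC)(CC)CC)[C@]1(CC(OS(C)(=O)=O)OC1)O2 | intermediate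
32 | enol ether (spiro 2,3-dihydrofuran; 12-OTES) | C[C@@H]1C[C@@H](O[Si](CC)(CC)CC)[C@H]2[C@@](C)(CO[Si](C)(C)C(C)(C)C)CCC[C@]2(C)[C@@]12C[C@@H](O[Si](CC)(CC)CC)[C@]1(C=COC1)O2 | intermediate
33 | C12 alcohol (6-OTES, 19-OTBS) | C[C@@H]1C[C@@H](O[Si](CC)(CC)CC)[C@H]2[C@@](C)(CO[Si](C)(C)C(C)(C)C)CCC[C@]2(C)[C@@]12C[C@@H](O)[C@]1(C=COC1)O2 | intermediate
34 | C12 ketone (6-OTES, 19-OTBS) | C[C@@H]1C[C@@H](O[Si](CC)(CC)CC)[C@H]2[C@@](C)(CO[Si](C)(C)C(C)(C)C)CCC[C@]2(C)[C@@]12CC(=O)[C@]1(C=COC1)O2 | intermediate
35 | CNP0176827.1 | C[C@@H]1C[C@@H](O)[C@H]2[C@@](C)(CO)CCC[C@]2(C)[C@@]12CC(=O)[C@]1(C=COC1)O2 | target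

Total step count: 25. Longest linear sequence: 21 steps (steps 1–7 and 12–25); the alkyne branch is steps 8–11.

Steps most likely to fail

Step 20. The carbene may be consumed by dimerisation, by attack on the furanone-ring oxygen (oxonium ylide) or by insertion next to the ester oxygen before it reaches C13–H. The fallback sets out from alcohol 25 and keeps the retentive insertion but changes the carbene class. Acylation with benzyl malonyl chloride and pyridine should give the mixed benzyl malonate F1. Diazo transfer (p-ABSA, Et3N, MeCN) should give the diazomalonate F2. Rh2(OAc)4 in refluxing CH2Cl2 should then deliver, through the longer-lived and more selective acceptor/acceptor carbene, the 14-benzyloxycarbonyl spiro lactone F3. Hydrogenolysis (H2, Pd/C, EtOAc) should give the 14-carboxy lactone F4, which should lose CO2 on warming in toluene and come back to the route at 29.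

Step 13. Ring closure at the congested C9 may stall at enone 20, or the acid needed to force it may enolise C13 or trigger Rupe-type dehydration. The fallback sets out from 19 and closes the ring before any C12 carbonyl exists. Lindlar semi-hydrogenation should give the (Z)-ene-diol F5. Catalytic CSA in CH2Cl2 should ionise the tertiary allylic C9–OH, and capture by the C13 hydroxyl on the α face should give the spiro 2,5-dihydrofuran F6. Hydroboration with 9-BBN and NaBO3 oxidation should place the hydroxyl on C12, the alkene carbon remote from quaternary C9, giving the C12 alcohol F7. Dess–Martin oxidation comes back to the route at 21.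

Step 2. Rate and face discrimination may be poor for a methyl-substituted quinone double bond with a weakly activated diene, giving low enantiomeric purity or the opposite sense. The fallback sets out from 3 and replaces steps 1–3. Thermal Diels–Alder reaction with (2E)-penta-2,4-dienoic acid (toluene, 80 °C) should give the racemic cis-fused adduct acid F8, already at the acid oxidation level. Et3N equilibration to the trans ring fusion and crystallisation with 1-phenylethylamine (the enantiomer that delivers 8 as the less soluble salt) should give the 1-phenylethylammonium salt F9 of the required acid. Acidification comes back to the route at 8.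

Further compounds
F1 | step 20 | C16 benzyl malonate | C[C@@H]1C[C@@H](O[Si](CC)(CC)CC)[C@H]2[C@@](C)(CO[Si](C)(C)C(C)(C)C)CCC[C@]2(C)[C@@]12C[C@@H](O[Si](CC)(CC)CC)[C@@H](COC(=O)CC(=O)OCc3ccccc3)O2
F2 | step 20 | C16 benzyl diazomalonate | C[C@@H]1C[C@@H](O[Si](CC)(CC)CC)[C@H]2[C@@](C)(CO[Si](C)(C)C(C)(C)C)CCC[C@]2(C)[C@@]12C[C@@H](O[Si](CC)(CC)CC)[C@@H](COC(=O)C(=[N+]=[N-])C(=O)OCc3ccccc3)O2
F3 | step 20 | 14-benzyloxycarbonyl spiro lactone (C14 epimers) | C[C@@H]1C[C@@H](O[Si](CC)(CC)CC)[C@H]2[C@@](C)(CO[Si](C)(C)C(C)(C)C)CCC[C@]2(C)[C@@]12C[C@@H](O[Si](CC)(CC)CC)[C@]1(C(C(=O)OCc3ccccc3)C(=O)OC1)O2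
F4 | step 20 | 14-carboxy spiro lactone (C14 epimers) | C[C@@H]1C[C@@H](O[Si](CC)(CC)CC)[C@H]2[C@@](C)(CO[Si](C)(C)C(C)(C)C)CCC[C@]2(C)[C@@]12C[C@@H](O[Si](CC)(CC)CC)[C@]1(C(C(=O)O)C(=O)OC1)O2
F5 | step 13 | (Z)-ene-diol (9β-OH, 13-OH, 16-OBn, 19,6β-olide) | C[C@@H]1C[C@H]2OC(=O)[C@@]3(C)CCC[C@](C)([C@]1(O)/C=C\[C@H](O)COCc1ccccc1)[C@@H]23
F6 | step 13 | spiro 2,5-dihydrofuran (9α,13-epoxy-11-ene, 16-OBn, 19,6β-olide) | C[C@@H]1C[C@H]2OC(=O)[C@@]3(C)CCC[C@](C)([C@@]14C=C[C@@H](COCc5ccccc5)O4)[C@@H]23
F7 | step 13 | C12 alcohol (O12 trans to C16, 16-OBn, 19,6β-olide) | C[C@@H]1C[C@H]2OC(=O)[C@@]3(C)CCC[C@](C)([C@@]14C[C@H](O)[C@@H](COCc5ccccc5)O4)[C@@H]23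
F8 | step 2 | racemic cis-fused adduct acid (enantiomer that leads on is drawn) | CC1=CC(=O)[C@@H]2[C@H](C(=O)O)C=CC[C@]2(C)C1=O
F9 | step 2 | 1-phenylethylammonium salt of acid 8 (the structure does not show the hand of the amine) | CC1=CC(=O)[C@H]2[C@H](C(=O)[O-])C=CC[C@]2(C)C1=O.CC([NH3+])c1ccccc1
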